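Ring atoms are labelled C1 (carbonyl), C2 (oxirane carbon carrying the methyl), C3 (oxirane CH), C4 (methylene), C5 (carbon carrying isopropenyl) and C6 (carbon carrying the ester oxygen). The route exploits the α,β-epoxy ketone C1–C2(–O–)C3 embedded in the six-membered carbocycle. Disconnecting C2–C3 and C2–O leads to an open-chain α-chloro ketone aldehyde, (3R,4R)-6-chloro-5-oxo-3-isopropenyl-4-silyloxyheptanal. Its C5 and C6 centres come from an anti-selective asymmetric allylboration of ethyl glyoxylate. One base-mediated intramolecular Darzens reaction then closes the cyclohexanone and the fused oxirane and sets C2 and C3. Desilylation and esterification with 4-(tigloyloxy)tiglic acid finish the synthesis.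

Key step: step 12

Remark on the chemistry (assumption): the (R)-configured phosphoric acid is taken to deliver the allyl group to the Re face of ethyl glyoxylate as it does with simple aldehydes; the configuration of 10 is to be checked (Mosher esters) before the material is carried on.

Step 1
Reactants: 1 propane-1,3-diol
Product: 2 3-[(4-methoxybenzyl)oxy]propan-1-ol
Conditions: NaH (1 equiv), 4-methoxybenzyl chloride, n-Bu4NI (cat.), THF, 0 °C → rt (diol in threefold excess)
Reagents that add atoms: 4-methoxybenzyl chloride, COc1ccc(CCl)cc1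
Why: Williamson etherification of the monoalkoxide, in which the excess of the symmetrical diol should hold dialkylation down; no stereocentre is involved.

Step 2
Reactants: 2 3-[(4-methoxybenzyl)oxy]propan-1-ol; 3 ethyl 2-(triphenylphosphoranylidene)propanoate
Product: 5 ethyl (E)-5-[(4-methoxybenzyl)oxy]-2-methylpent-2-enoate, via 3-[(4-methoxybenzyl)oxy]propanal 4 (not isolated)
Conditions: PhI(OAc)2, TEMPO (cat.), CH2Cl2, rt; then 3, rt
Reagents that add atoms: none
Why: Nitroxyl-catalysed oxidation to the aldehyde is followed in the same flask by Wittig olefination with the stabilised α-methyl ylide, which should give the (E)-trisubstituted enoate and spares the elimination-prone β-alkoxy aldehyde an isolation.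

Step 3
Reactants: 5 ethyl (E)-5-[(4-methoxybenzyl)oxy]-2-methylpent-2-enoate
Product: 6 (E)-5-[(4-methoxybenzyl)oxy]-2-methylpent-2-en-1-ol
Conditions: i-Bu2AlH (2.2 equiv), CH2Cl2, −78 °C; aq. KNaC4H4O6 (sodium potassium tartrate)
Reagents that add atoms: none
Why: Hydride 1,2-reduction of the conjugated ester by i-Bu2AlH should stop at the allylic alcohol and leave the alkene geometry and the benzyl-type ether untouched.

Step 4
Reactants: 6 (E)-5-[(4-methoxybenzyl)oxy]-2-methylpent-2-en-1-ol
Product: 7 2-{(E)-5-[(4-methoxybenzyl)oxy]-2-methylpent-2-en-1-yl}-4,4,5,5-tetramethyl-1,3,2-dioxaborolane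
Conditions: B2pin2, [Pd(MeCN)4](BF4)2 (5 mol %), DMSO/MeOH, 50 °C
Reagents that add atoms: bis(pinacolato)diboron, CC1(C)OB(OC1(C)C)B1OC(C)(C)C(C)(C)O1
Why: Palladium-catalysed allylic borylation of the free alcohol (Miyaura-type substitution through an η3-allyl complex) should deliver boron to the unsubstituted terminus while the syn-configured allyl unit keeps the E geometry.

Step 5
Reactants: 7 2-{(E)-5-[(4-methoxybenzyl)oxy]-2-methylpent-2-en-1-yl}-4,4,5,5-tetramethyl-1,3,2-dioxaborolane; 8 ethyl glyoxylate
Product: 10 ethyl (2R,3R)-2-hydroxy-3-{2-[(4-methoxybenzyl)oxy]ethyl}-4-methylpent-4-enoate, via O-boryl adduct 9 (not isolated)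
Conditions: 8 (freshly distilled, 1.5 equiv), (R)-TRIP phosphoric acid [(R)-3,3'-bis(2,4,6-triisopropylphenyl)-1,1'-binaphthyl-2,2'-diyl hydrogen phosphate] (5 mol %), 4 Å MS, toluene, −60 °C; aq. NaHCO3
Reagents that add atoms: none
Why: Chiral-Brønsted-acid-catalysed allylboration through a closed six-membered chair transition state, in which the E geometry of 7 places the γ-chain equatorial and so fixes the anti (2R,3R) relationship, the acid bound to a boronate oxygen and to the formyl hydrogen should expose the Re face of the aldehyde and set C2 as R, and the allylic transposition creates the isopropenyl group.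

Step 6
Reactants: 10 ethyl (2R,3R)-2-hydroxy-3-{2-[(4-methoxybenzyl)oxy]ethyl}-4-methylpent-4-enoate
Product: 11 (2R,3R)-2-hydroxy-N-methoxy-3-{2-[(4-methoxybenzyl)oxy]ethyl}-N,4-dimethylpent-4-enamide
Conditions: MeNHOMe·HCl, i-PrMgCl (excess), THF, −20 → 0 °C
Reagents that add atoms: N,O-dimethylhydroxylamine hydrochloride, CNOC.Cl
Why: Aminolysis of the ester by the chloromagnesium amide (Weinreb amide formation) should proceed without touching the stereocentres, since C2 carries an alkoxide under these conditions and is not enolised.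

Step 7
Reactants: 11 (2R,3R)-2-hydroxy-N-methoxy-3-{2-[(4-methoxybenzyl)oxy]ethyl}-N,4-dimethylpent-4-enamide
Product: 12 (2R,3R)-2-[(tert-butyldimethylsilyl)oxy]-N-methoxy-3-{2-[(4-methoxybenzyl)oxy]ethyl}-N,4-dimethylpent-4-enamide
Conditions: TBSOTf, 2,6-lutidine, CH2Cl2, −78 → 0 °C
Reagents that add atoms: tert-butyldimethylsilyl trifluoromethanesulfonate, CC(C)(C)[Si](C)(C)OS(=O)(=O)C(F)(F)F
Why: O-Silylation of the hindered secondary alcohol with the silyl triflate and a non-nucleophilic base installs the bulky ether that later keeps O6 equatorial and shields C6–H.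

Step 8
Reactants: 12 (2R,3R)-2-[(tert-butyldimethylsilyl)oxy]-N-methoxy-3-{2-[(4-methoxybenzyl)oxy]ethyl}-N,4-dimethylpent-4-enamide
Product: 13 (4R,5R)-4-[(tert-butyldimethylsilyl)oxy]-5-{2-[(4-methoxybenzyl)oxy]ethyl}-6-methylhept-6-en-3-one
Conditions: EtMgBr, THF, 0 °C; H2O
Reagents that add atoms: ethylmagnesium bromide, CC[Mg]Br
Why: Weinreb ketone synthesis, in which the chelated tetrahedral adduct should survive until work-up and so prevent a second addition.

Step 9
Reactants: 13 (4R,5R)-4-[(tert-butyldimethylsilyl)oxy]-5-{2-[(4-methoxybenzyl)oxy]ethyl}-6-methylhept-6-en-3-one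
Product: 15 (4R,5R)-4-[(tert-butyldimethylsilyl)oxy]-2-chloro-5-{2-[(4-methoxybenzyl)oxy]ethyl}-6-methylhept-6-en-3-one (C2 epimers), via lithium (Z)-enolate 14 (not isolated)
Conditions: LiN(SiMe3)2, THF, −78 °C; then NCS, −78 °C; AcOH quench
Reagents that add atoms: N-chlorosuccinimide, O=C1CCC(=O)N1Cl
Why: Kinetic deprotonation by the hindered amide base should occur at the accessible CH2 of the ethyl group and not at the silyloxy-bearing methine, and the enolate is chlorinated by NCS (electrophilic α-halogenation), the new C–Cl centre forming unselectively, which is harmless because it is enolised again in step 12.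

Step 10
Reactants: 15 (4R,5R)-4-[(tert-butyldimethylsilyl)oxy]-2-chloro-5-{2-[(4-methoxybenzyl)oxy]ethyl}-6-methylhept-6-en-3-one
Product: 16 (4R,5R)-4-[(tert-butyldimethylsilyl)oxy]-2-chloro-5-(2-hydroxyethyl)-6-methylhept-6-en-3-one (C2 epimers)
Conditions: DDQ, CH2Cl2/aq. NaH2PO4–Na2HPO4 buffer (pH 7), 0 °C
Reagents that add atoms: none
Why: Oxidative cleavage of the electron-rich 4-methoxybenzyl ether by DDQ (hydride abstraction, then hydrolysis of the oxocarbenium ion) under neutral conditions should leave the silyl ether, the chloro ketone and the 1,1-disubstituted alkene alone, the product possibly resting in part as its six-membered hemiketal.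

Step 11
Reactants: 16 (4R,5R)-4-[(tert-butyldimethylsilyl)oxy]-2-chloro-5-(2-hydroxyethyl)-6-methylhept-6-en-3-one
Product: 17 (3R,4R)-4-[(tert-butyldimethylsilyl)oxy]-6-chloro-5-oxo-3-(prop-1-en-2-yl)heptanal (C6 epimers)
Conditions: Dess–Martin periodinane, CH2Cl2, 0 °C → rt; crude product used at once
Reagents that add atoms: none
Why: Dess–Martin oxidation of the primary alcohol under non-basic conditions should drain the open-chain form from any hemiketal and gives an aldehyde with no stereocentre at its α-carbon, so that the base-sensitive precursor is released only in the last step before ring closure.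

Step 12
Reactants: 17 (3R,4R)-4-[(tert-butyldimethylsilyl)oxy]-6-chloro-5-oxo-3-(prop-1-en-2-yl)heptanal
Product: 19 (1S,3R,4R,6S)-3-[(tert-butyldimethylsilyl)oxy]-1-methyl-4-(prop-1-en-2-yl)-7-oxabicyclo[4.1.0]heptan-2-one, via chlorohydrin alkoxide 18 (not isolated)
Conditions: Cs2CO3 (2 equiv), MeCN (0.01 M), 0 °C → rt
Reagents that add atoms: none
Why: Cs2CO3 should deprotonate C2, whose hydrogen is acidified by both the carbonyl group and chlorine, and the enolate adds reversibly to the tethered C3 aldehyde; the alkoxide so formed then expels chloride from C2 by backside attack, which is an intramolecular Darzens condensation, the closest known reaction type being the Darzens reaction of α-chloro ketones with aldehydes. The carbocycle closes in a 6-(enolendo)-exo-trig aldol step (both enolate carbons, C1 and C2, lie in the new ring) and the oxirane in a 3-exo-tet substitution. C3 and C2 are set by the resident C5 and C6 centres: in the chair that keeps isopropenyl and silyloxy equatorial, only the chlorohydrin with axial O3 on the face opposite isopropenyl and axial chlorine on the isopropenyl face has the antiperiplanar O–C3–C2–Cl array, so the oxirane oxygen ends anti to isopropenyl and syn to O6, and inversion at C2 turns the methyl group to the isopropenyl face. The other trans-chlorohydrin would have to react from the chair with both substituents axial, where the alkoxide meets isopropenyl and chlorine meets the silyloxy group in 1,3-diaxial contacts, and the cis-chlorohydrins cannot reach antiperiplanarity at all, so with a reversible aldol step and an irreversible ring closure the material should drain through 18 (Curtin–Hammett control). Chemoselectivity is needed as well: enolates at C6 or C4 could only close four-membered rings and revert, and a weak heterogeneous base at high dilution should spare the C6 stereocentre and suppress intermolecular aldol reactions.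

Step 13
Reactants: 19 (1S,3R,4R,6S)-3-[(tert-butyldimethylsilyl)oxy]-1-methyl-4-(prop-1-en-2-yl)-7-oxabicyclo[4.1.0]heptan-2-one
Product: 20 (1S,3R,4R,6S)-3-hydroxy-1-methyl-4-(prop-1-en-2-yl)-7-oxabicyclo[4.1.0]heptan-2-one
Conditions: HF·pyridine, pyridine, THF, 0 °C → rt
Reagents that add atoms: none
Why: Fluoride-driven cleavage of the Si–O bond by pyridine-buffered HF·pyridine should occur in a weakly acidic medium that avoids enolisation at C6, while the oxirane of an α,β-epoxy ketone is a poor substrate for acid-promoted opening because the carbonyl group disfavours positive charge at C2.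

Step 14
Reactants: 21 tert-butyl 2-(triphenylphosphoranylidene)propanoate; 22 glycolaldehyde dimer (1,4-dioxane-2,5-diol)
Product: 24 tert-butyl (E)-4-hydroxy-2-methylbut-2-enoate, via glycolaldehyde 23 (not isolated)
Conditions: CH2Cl2, reflux
Reagents that add atoms: none
Why: Wittig olefination of monomeric glycolaldehyde, released from the dimer on warming, with the stabilised α-methyl ylide should give the (E)-enoate and tolerates the free hydroxyl group.

Step 15
Reactants: 24 tert-butyl (E)-4-hydroxy-2-methylbut-2-enoate; 25 tiglic acid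
Product: 26 tert-butyl (E)-2-methyl-4-{[(E)-2-methylbut-2-enoyl]oxy}but-2-enoate
Conditions: DCC, DMAP (cat.), CH2Cl2, 0 °C → rt
Reagents that add atoms: none
Why: Steglich esterification (carbodiimide activation, DMAP acyl transfer) of the unhindered primary allylic alcohol with tiglic acid, whose (E)-alkene is the thermodynamically favoured isomer and should not isomerise.

Step 16
Reactants: 26 tert-butyl (E)-2-methyl-4-{[(E)-2-methylbut-2-enoyl]oxy}but-2-enoate
Product: 27 (E)-2-methyl-4-{[(E)-2-methylbut-2-enoyl]oxy}but-2-enoic acid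
Conditions: CF3CO2H, CH2Cl2, 0 °C → rt
Reagents that add atoms: none
Why: Acidolysis of the tert-butyl ester by loss of the tert-butyl cation as 2-methylpropene frees the acid without hydrolytic conditions, and the primary allylic tiglate should survive because ionisation next to an electron-poor alkene is disfavoured.

Step 17
Reactants: 20 (1S,3R,4R,6S)-3-hydroxy-1-methyl-4-(prop-1-en-2-yl)-7-oxabicyclo[4.1.0]heptan-2-one; 27 (E)-2-methyl-4-{[(E)-2-methylbut-2-enoyl]oxy}but-2-enoic acid
Product: 28 (1S,3R,4R,6S)-1-methyl-2-oxo-4-(prop-1-en-2-yl)-7-oxabicyclo[4.1.0]heptan-3-yl (E)-2-methyl-4-{[(E)-2-methylbut-2-enoyl]oxy}but-2-enoate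
Conditions: DCC, DMAP (cat.), CH2Cl2, 0 °C → rt
Reagents that add atoms: none
Why: Steglich esterification acylates the secondary alcohol at oxygen, so the C6–O bond and its configuration are retained, and a catalytic amount of DMAP at low temperature should keep the now more acidic C6–H from epimerising.

Compound list
1 | propane-1,3-diol | OCCCO | starting material
2 | 3-[(4-methoxybenzyl)oxy]propan-1-ol | COc1ccc(COCCCO)cc1 | intermediate
3 | ethyl 2-(triphenylphosphoranylidene)propanoate | CCOC(=O)C(C)=P(c1ccccc1)(c1ccccc1)c1ccccc1 | starting material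
4 | 3-[(4-methoxybenzyl)oxy]propanal | COc1ccc(COCCC=O)cc1 | intermediate (not isolated)
5 | ethyl (E)-5-[(4-methoxybenzyl)oxy]-2-methylpent-2-enoate | CCOC(=O)/C(C)=C/CCOCc1ccc(OC)cc1 | intermediate
6 | (E)-5-[(4-methoxybenzyl)oxy]-2-methylpent-2-en-1-ol | OC/C(C)=C/CCOCc1ccc(OC)cc1 | intermediate
7 | 2-{(E)-5-[(4-methoxybenzyl)oxy]-2-methylpent-2-en-1-yl}-4,4,5,5-tetramethyl-1,3,2-dioxaborolane | CC1(C)OB(C/C(C)=C/CCOCc2ccc(OC)cc2)OC1(C)C | intermediate
8 | ethyl glyoxylate | O=CC(=O)OCC | starting material
9 | ethyl (2R,3R)-3-{2-[(4-methoxybenzyl)oxy]ethyl}-4-methyl-2-[(4,4,5,5-tetramethyl-1,3,2-dioxaborolan-2-yl)oxy]pent-4-enoate (O-boryl adduct) | C=C(C)[C@@H](CCOCc1ccc(OC)cc1)[C@@H](OB1OC(C)(C)C(C)(C)O1)C(=O)OCC | intermediate (not isolated)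
10 | ethyl (2R,3R)-2-hydroxy-3-{2-[(4-methoxybenzyl)oxy]ethyl}-4-methylpent-4-enoate | C=C(C)[C@@H](CCOCc1ccc(OC)cc1)[C@@H](O)C(=O)OCC | intermediate
11 | (2R,3R)-2-hydroxy-N-methoxy-3-{2-[(4-methoxybenzyl)oxy]ethyl}-N,4-dimethylpent-4-enamide | C=C(C)[C@@H](CCOCc1ccc(OC)cc1)[C@@H](O)C(=O)N(C)OC | intermediate
12 | (2R,3R)-2-[(tert-butyldimethylsilyl)oxy]-N-methoxy-3-{2-[(4-methoxybenzyl)oxy]ethyl}-N,4-dimethylpent-4-enamide | C=C(C)[C@@H](CCOCc1ccc(OC)cc1)[C@@H](O[Si](C)(C)C(C)(C)C)C(=O)N(C)OC | intermediate
13 | (4R,5R)-4-[(tert-butyldimethylsilyl)oxy]-5-{2-[(4-methoxybenzyl)oxy]ethyl}-6-methylhept-6-en-3-one | C=C(C)[C@@H](CCOCc1ccc(OC)cc1)[C@@H](O[Si](C)(C)C(C)(C)C)C(=O)CC | intermediate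
14 | lithium (Z)-enolate of 13 (deprotonated at C2) | C=C(C)[C@@H](CCOCc1ccc(OC)cc1)[C@@H](O[Si](C)(C)C(C)(C)C)/C(O[Li])=C/C | intermediate (not isolated)
15 | (4R,5R)-4-[(tert-butyldimethylsilyl)oxy]-2-chloro-5-{2-[(4-methoxybenzyl)oxy]ethyl}-6-methylhept-6-en-3-one (C2 epimers) | C=C(C)[C@@H](CCOCc1ccc(OC)cc1)[C@@H](O[Si](C)(C)C(C)(C)C)C(=O)C(C)Cl | intermediate
16 | (4R,5R)-4-[(tert-butyldimethylsilyl)oxy]-2-chloro-5-(2-hydroxyethyl)-6-methylhept-6-en-3-one (C2 epimers) | C=C(C)[C@@H](CCO)[C@@H](O[Si](C)(C)C(C)(C)C)C(=O)C(C)Cl | intermediate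
17 | (3R,4R)-4-[(tert-butyldimethylsilyl)oxy]-6-chloro-5-oxo-3-(prop-1-en-2-yl)heptanal (C6 epimers) | C=C(C)[C@@H](CC=O)[C@@H](O[Si](C)(C)C(C)(C)C)C(=O)C(C)Cl | intermediate (key-step precursor)
18 | (2R,3S,5R,6R)-6-[(tert-butyldimethylsilyl)oxy]-2-chloro-3-hydroxy-2-methyl-5-(prop-1-en-2-yl)cyclohexan-1-one, present as its caesium alkoxide | C=C(C)[C@H]1C[C@H](O)[C@@](C)(Cl)C(=O)[C@@H]1O[Si](C)(C)C(C)(C)C | intermediate (not isolated)
19 | (1S,3R,4R,6S)-3-[(tert-butyldimethylsilyl)oxy]-1-methyl-4-(prop-1-en-2-yl)-7-oxabicyclo[4.1.0]heptan-2-one | C=C(C)[C@H]1C[C@@H]2O[C@]2(C)C(=O)[C@@H]1O[Si](C)(C)C(C)(C)C | intermediate (key-step product)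
20 | (1S,3R,4R,6S)-3-hydroxy-1-methyl-4-(prop-1-en-2-yl)-7-oxabicyclo[4.1.0]heptan-2-one | C=C(C)[C@H]1C[C@@H]2O[C@]2(C)C(=O)[C@@H]1O | intermediate
21 | tert-butyl 2-(triphenylphosphoranylidene)propanoate | CC(C)(C)OC(=O)C(C)=P(c1ccccc1)(c1ccccc1)c1ccccc1 | starting material
22 | glycolaldehyde dimer (1,4-dioxane-2,5-diol) | OC1COC(O)CO1 | starting material
23 | glycolaldehyde | OCC=O | intermediate (not isolated)
24 | tert-butyl (E)-4-hydroxy-2-methylbut-2-enoate | CC(C)(C)OC(=O)/C(C)=C/CO | intermediate
25 | tiglic acid, (E)-2-methylbut-2-enoic acid | C/C=C(\C)C(=O)O | starting material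
26 | tert-butyl (E)-2-methyl-4-{[(E)-2-methylbut-2-enoyl]oxy}but-2-enoate | CC(C)(C)OC(=O)/C(C)=C/COC(=O)/C(C)=C/C | intermediate
27 | (E)-2-methyl-4-{[(E)-2-methylbut-2-enoyl]oxy}but-2-enoic acid | OC(=O)/C(C)=C/COC(=O)/C(C)=C/C | intermediate
28 | (1S,3R,4R,6S)-1-methyl-2-oxo-4-(prop-1-en-2-yl)-7-oxabicyclo[4.1.0]heptan-3-yl (E)-2-methyl-4-{[(E)-2-methylbut-2-enoyl]oxy}but-2-enoate | C=C(C)[C@H]1C[C@@H]2O[C@]2(C)C(=O)[C@@H]1OC(=O)/C(C)=C/COC(=O)/C(C)=C/C | target

Total step count: 17 (steps 14–16 build the side-chain acid in a separate branch).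
Longest linear sequence: 14 (steps 1–13 and 17).

Steps most likely to fail

1. Step 12. The enolisable aldehyde may condense between molecules faster than the ring closes. Closure may also run through the chlorohydrin of the other facial series, and C6 may epimerise under base. The fallback sets out from ketone 13 and leaves the halogen out. DDQ in buffered CH2Cl2 should give the alcohol (4R,5R)-4-[(tert-butyldimethylsilyl)oxy]-5-(2-hydroxyethyl)-6-methylhept-6-en-3-one F1. Dess–Martin oxidation should give the keto aldehyde (3R,4R)-4-[(tert-butyldimethylsilyl)oxy]-5-oxo-3-(prop-1-en-2-yl)heptanal F2. An intramolecular aldol condensation (dibenzylammonium trifluoroacetate, toluene, 50 °C) should then give the enone (5R,6R)-6-[(tert-butyldimethylsilyl)oxy]-2-methyl-5-(prop-1-en-2-yl)cyclohex-2-en-1-one F3, a 6-silyloxy carvone. Weitz–Scheffer epoxidation (H2O2, NaOH, MeOH, 0 °C) should add hydroperoxide to C3 on the face opposite the C5 isopropenyl group, as carvone itself does, and the route is rejoined at 19.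

2. Step 5. The very electrophilic glyoxylate may react without the catalyst and so erode the enantiomeric purity, or the facial preference may be weaker than, or opposite to, that found with simple aldehydes. The fallback sets out from 7 and 8 and gives up catalytic control. The uncatalysed allylboration (toluene, rt) should still be anti-selective through the chair transition state and give 9 together with its mirror image, the O-boryl adduct ethyl (2S,3S)-3-{2-[(4-methoxybenzyl)oxy]ethyl}-4-methyl-2-[(4,4,5,5-tetramethyl-1,3,2-dioxaborolan-2-yl)oxy]pent-4-enoate F4. After hydrolysis the racemic hydroxy ester is resolved by preparative chromatography on a chiral stationary phase, which removes the enantiomer ethyl (2S,3S)-2-hydroxy-3-{2-[(4-methoxybenzyl)oxy]ethyl}-4-methylpent-4-enoate F5, and the route is rejoined at 10.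

3. Step 9. Proton transfer between the chloro ketone and unreacted enolate may lead to over-chlorination and recovered ketone, and any enolisation toward the silyloxy-bearing carbon would erode C4. The fallback sets out from 13 and separates enolisation from halogenation. The kinetic enolate is trapped (LiN(SiMe3)2, Me3SiCl, THF, −78 °C) and isolated as the silyl enol ether (2Z,4R,5R)-4-[(tert-butyldimethylsilyl)oxy]-5-{2-[(4-methoxybenzyl)oxy]ethyl}-6-methyl-3-[(trimethylsilyl)oxy]hepta-2,6-diene F6, whose regiochemistry can be checked. It is then chlorinated under base-free conditions with NCS (THF, 0 °C), and the route is rejoined at 15.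

Further compounds
F1 | step 12 | (4R,5R)-4-[(tert-butyldimethylsilyl)oxy]-5-(2-hydroxyethyl)-6-methylhept-6-en-3-one | C=C(C)[C@@H](CCO)[C@@H](O[Si](C)(C)C(C)(C)C)C(=O)CC
F2 | step 12 | (3R,4R)-4-[(tert-butyldimethylsilyl)oxy]-5-oxo-3-(prop-1-en-2-yl)heptanal | C=C(C)[C@@H](CC=O)[C@@H](O[Si](C)(C)C(C)(C)C)C(=O)CC
F3 | step 12 | (5R,6R)-6-[(tert-butyldimethylsilyl)oxy]-2-methyl-5-(prop-1-en-2-yl)cyclohex-2-en-1-one | C=C(C)[C@H]1CC=C(C)C(=O)[C@@H]1O[Si](C)(C)C(C)(C)C
F4 | step 5 | ethyl (2S,3S)-3-{2-[(4-methoxybenzyl)oxy]ethyl}-4-methyl-2-[(4,4,5,5-tetramethyl-1,3,2-dioxaborolan-2-yl)oxy]pent-4-enoate | C=C(C)[C@H](CCOCc1ccc(OC)cc1)[C@H](OB1OC(C)(C)C(C)(C)O1)C(=O)OCC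
F5 | step 5 | ethyl (2S,3S)-2-hydroxy-3-{2-[(4-methoxybenzyl)oxy]ethyl}-4-methylpent-4-enoate | C=C(C)[C@H](CCOCc1ccc(OC)cc1)[C@H](O)C(=O)OCC
F6 | step 9 | (2Z,4R,5R)-4-[(tert-butyldimethylsilyl)oxy]-5-{2-[(4-methoxybenzyl)oxy]ethyl}-6-methyl-3-[(trimethylsilyl)oxy]hepta-2,6-diene | C=C(C)[C@@H](CCOCc1ccc(OC)cc1)[C@@H](O[Si](C)(C)C(C)(C)C)/C(O[Si](C)(C)C)=C/C
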